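**Plan**
Enabling feature: in the benzene ring the two hydroxylated carbons and the carbon bearing the 2-acetoxytridecyl chain alternate with three CH carbons. The six ring atoms therefore map onto C2–C7 of a 3,5,7-triketo acyl chain whose C9 is the carbinol carbon.
Cuts: first the O–acetyl bonds. Then one ring C–H next to the side chain is traced back to a lost CO2Me group. Then the ring bond between that carbon (C2) and the chain-bearing carbon (C7) is cut, and finally C6–C7 of the open chain.
Forward: the C14 hydroxy acid becomes a silylated N-methoxy-N-methylamide, and a C6 keto-dioxinone dianion is joined to it in one C–C bond formation. The dioxinone is opened to the methyl triketo ester, and the only ring closes by C2-to-C7 aldol condensation.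
Endgame: saponification, decarboxylation and desilylation in one flask, then peracetylation, then selective removal of the two aryl acetates.
Stereochemistry: the single (R) centre is bought with (R)-3-hydroxytetradecanoic acid. Its C–O bond is never broken and the descriptor stays R throughout.

Key step: step 6

Assumption: all β-polycarbonyl compounds are drawn as their all-keto tautomers, although they will exist as keto–enol mixtures.

**Step 1**
Reactants: 1 (R)-3-hydroxytetradecanoic acid
Product: 2 (R)-3-hydroxy-N-methoxy-N-methyltetradecanamide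
Conditions: MeNH(OMe)·HCl, EDC·HCl, HOBt, N-methylmorpholine, CH2Cl2, 0 °C → rt
Reagents that add atoms: N,O-dimethylhydroxylamine hydrochloride, CNOC.Cl
Why: Carbodiimide/HOBt amide coupling, in which the free amine captures the active ester much faster than the secondary hydroxyl does and the C3 stereocentre takes no part.

**Step 2**
Reactants: 2 (R)-3-hydroxy-N-methoxy-N-methyltetradecanamide
Product: 3 (R)-3-(tert-butyldimethylsilyloxy)-N-methoxy-N-methyltetradecanamide
Conditions: TBSCl, imidazole, DMF, rt
Reagents that add atoms: tert-butyldimethylsilyl chloride, CC(C)(C)[Si](C)(C)Cl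
Why: Imidazole-promoted silylation of a secondary alcohol, which leaves the C–O bond untouched and installs a bulky, poor leaving group that guards the later β-oxygenated carbonyl compounds against elimination.

**Step 3**
Reactants: 4 2,2,6-trimethyl-4H-1,3-dioxin-4-one; 5 acetyl chloride
Product: 6 2,2-dimethyl-6-(2-oxopropyl)-4H-1,3-dioxin-4-one
Conditions: 4 (2 equiv), LiN(SiMe3)2 (2 equiv), THF, −78 °C; then 5 (1 equiv), −78 °C; 1 M HCl quench
Reagents that add atoms: none
Why: γ-Selective C-acylation (vinylogous Claisen condensation) of the lithium dienolate of the dioxinone with an acid chloride, the second equivalent of dienolate absorbing the acidic proton of the product.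

**Step 4**
Reactants: 6 2,2-dimethyl-6-(2-oxopropyl)-4H-1,3-dioxin-4-one; 3 (R)-3-(tert-butyldimethylsilyloxy)-N-methoxy-N-methyltetradecanamide
Product: 7 (R)-6-[6-(tert-butyldimethylsilyloxy)-2,4-dioxoheptadecyl]-2,2-dimethyl-4H-1,3-dioxin-4-one
Conditions: 6, LiN(i-Pr)2 (2 equiv per 6), THF, −78 → −40 °C; then 3, −78 → −20 °C; AcOH quench at −78 °C
Reagents that add atoms: none
Why: Claisen-type acylation of a 1,3-dicarbonyl dianion at its terminal, last-formed and most nucleophilic carbon (Weinreb ketone synthesis), in which the chelated tetrahedral adduct survives until the quench, so that neither over-addition nor extra base demand arises.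

**Step 5**
Reactants: 7 (R)-6-[6-(tert-butyldimethylsilyloxy)-2,4-dioxoheptadecyl]-2,2-dimethyl-4H-1,3-dioxin-4-one
Product: 9 methyl (R)-9-(tert-butyldimethylsilyloxy)-3,5,7-trioxoicosanoate, via acylketene 8 (not isolated)
Conditions: MeOH (excess), toluene, 110 °C, sealed tube; evaporate, crude 9 taken on
Reagents that add atoms: methanol, CO
Why: Retro-hetero-Diels–Alder fragmentation of the dioxinone expels acetone, and the acylketene is captured by the excess methanol faster than by its own C5 enol, a standard neutral entry to β-keto esters.

**Step 6**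
Reactants: 9 methyl (R)-9-(tert-butyldimethylsilyloxy)-3,5,7-trioxoicosanoate
Product: 11 methyl (R)-2,4-dihydroxy-6-[2-(tert-butyldimethylsilyloxy)tridecyl]benzoate, via aldol carbinol 10 (not isolated)
Conditions: Cs2CO3, MeOH, 0 °C → rt; then AcOH, rt
Reagents that add atoms: none
Why: Carbonate in methanol converts 9 into its enolates, and the C2 carbon, flanked by the ester and the C3 ketone, adds to the C7 ketone to give carbinol 10; loss of water across C2–C7 and enolisation of the C3 and C5 carbonyl groups, completed on buffering with AcOH, then give the benzene ring of 11. The closest known reaction type is the biomimetic intramolecular aldol condensation–aromatisation of 3,5,7-triketo esters to 6-alkyl-2,4-dihydroxybenzoates, which is established also for chains that carry a protected hydroxyl group at C9. The single ring closes in the 6-(enolexo)-exo-trig mode through the ester-side enolate of C2. No stereocentre is created in 11, since the two ring centres of 10 disappear on aromatisation, and C9 is only a spectator. Site selectivity is needed against the C6-to-C1 Claisen closure, the lactonisation of the C5 enol onto C1 and the C8-to-C3 aldol; it is secured because the C7 alkyl ketone is a better electrophile than the ester, because attack on the ester is reversible in methanol whereas aromatisation is not, and because C8 is activated by one carbonyl group only and is not deprotonated by carbonate. The same argument, together with the poor leaving-group ability of the bulky silyloxy group, holds back β-elimination at C8–C9 until the ketone has been consumed.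

**Step 7**
Reactants: 11 methyl (R)-2,4-dihydroxy-6-[2-(tert-butyldimethylsilyloxy)tridecyl]benzoate
Product: 14 (R)-5-(2-hydroxytridecyl)benzene-1,3-diol, via resorcylic acid 12 (not isolated), via silyl ether 13 (not isolated)
Conditions: NaOH (5 M aq.), MeOH, 100 °C, sealed tube, Ar; cool, then HCl (6 M aq.) to pH 1, THF, rt
Reagents that add atoms: none
Why: Saponification of the resorcylate is followed by protodecarboxylation of the electron-rich ortho,para-dihydroxybenzoate (retro-Kolbe–Schmitt reaction, the CO2 being fixed as carbonate) and only then by acid hydrolysis of the silyl ether, an order that keeps the freed alcohol from lactonising onto a carboxyl group.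

**Step 8**
Reactants: 14 (R)-5-(2-hydroxytridecyl)benzene-1,3-diol
Product: 15 (R)-5-(2-acetoxytridecyl)-1,3-phenylene diacetate
Conditions: Ac2O, pyridine, DMAP (cat.), CH2Cl2, rt
Reagents that add atoms: acetic anhydride, CC(=O)OC(C)=O
Why: DMAP-catalysed exhaustive acetylation of both phenols and the secondary alcohol, with retention at the carbinol carbon because only O–H bonds react.

**Step 9**
Reactants: 15 (R)-5-(2-acetoxytridecyl)-1,3-phenylene diacetate
Product: 16 (R)-1-(3,5-dihydroxyphenyl)tridecan-2-yl acetate
Conditions: NH4OAc, aq. MeOH, rt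
Reagents that add atoms: none
Why: Chemoselective transesterification of aryl acetates, in which phenoxide is a far better leaving group than a secondary alkoxide, so the neutral NH4OAc medium removes only the two aryl acetates.

**Compound list**
1 | (R)-3-hydroxytetradecanoic acid | CCCCCCCCCCC[C@H](CC(O)=O)O | starting material
2 | (R)-3-hydroxy-N-methoxy-N-methyltetradecanamide | CCCCCCCCCCC[C@H](CC(=O)N(C)OC)O | intermediate
3 | (R)-3-(tert-butyldimethylsilyloxy)-N-methoxy-N-methyltetradecanamide | CCCCCCCCCCC[C@H](CC(=O)N(C)OC)O[Si](C)(C)C(C)(C)C | intermediate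
4 | 2,2,6-trimethyl-4H-1,3-dioxin-4-one | CC1=CC(=O)OC(C)(C)O1 | starting material
5 | acetyl chloride | CC(Cl)=O | starting material
6 | 2,2-dimethyl-6-(2-oxopropyl)-4H-1,3-dioxin-4-one | CC(=O)CC1=CC(=O)OC(C)(C)O1 | intermediate
7 | (R)-6-[6-(tert-butyldimethylsilyloxy)-2,4-dioxoheptadecyl]-2,2-dimethyl-4H-1,3-dioxin-4-one | CCCCCCCCCCC[C@H](CC(=O)CC(=O)CC1=CC(=O)OC(C)(C)O1)O[Si](C)(C)C(C)(C)C | intermediate
8 | (R)-9-(tert-butyldimethylsilyloxy)-3,5,7-trioxoicos-1-en-1-one (acylketene, not isolated) | CCCCCCCCCCC[C@H](CC(=O)CC(=O)CC(=O)C=C=O)O[Si](C)(C)C(C)(C)C | intermediate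
9 | methyl (R)-9-(tert-butyldimethylsilyloxy)-3,5,7-trioxoicosanoate | CCCCCCCCCCC[C@H](CC(=O)CC(=O)CC(=O)CC(=O)OC)O[Si](C)(C)C(C)(C)C | intermediate
10 | methyl 2-hydroxy-4,6-dioxo-2-[(R)-2-(tert-butyldimethylsilyloxy)tridecyl]cyclohexane-1-carboxylate (aldol carbinol, not isolated; the two transient ring centres are undefined) | CCCCCCCCCCC[C@H](CC1(O)CC(=O)CC(=O)C1C(=O)OC)O[Si](C)(C)C(C)(C)C | intermediate
11 | methyl (R)-2,4-dihydroxy-6-[2-(tert-butyldimethylsilyloxy)tridecyl]benzoate | CCCCCCCCCCC[C@H](Cc1cc(O)cc(O)c1C(=O)OC)O[Si](C)(C)C(C)(C)C | intermediate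
12 | (R)-2,4-dihydroxy-6-[2-(tert-butyldimethylsilyloxy)tridecyl]benzoic acid (present as its sodium salt, not isolated) | CCCCCCCCCCC[C@H](Cc1cc(O)cc(O)c1C(O)=O)O[Si](C)(C)C(C)(C)C | intermediate
13 | (R)-5-[2-(tert-butyldimethylsilyloxy)tridecyl]benzene-1,3-diol (not isolated) | CCCCCCCCCCC[C@H](Cc1cc(O)cc(O)c1)O[Si](C)(C)C(C)(C)C | intermediate
14 | (R)-5-(2-hydroxytridecyl)benzene-1,3-diol | CCCCCCCCCCC[C@H](Cc1cc(O)cc(O)c1)O | intermediate
15 | (R)-5-(2-acetoxytridecyl)-1,3-phenylene diacetate | CCCCCCCCCCC[C@H](Cc1cc(OC(C)=O)cc(OC(C)=O)c1)OC(C)=O | intermediate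
16 | (R)-1-(3,5-dihydroxyphenyl)tridecan-2-yl acetate (CNP0241330.1) | CCCCCCCCCCC[C@H](Cc1cc(O)cc(O)c1)OC(C)=O | target

**Step count**
Total step count: 9.
Longest linear sequence: 8 (steps 1, 2, 4, 5, 6, 7, 8, 9). Step 3 lies on the short branch.

**Steps most likely to fail**

Step 4.
- What may go wrong: the strongly basic dianion may deprotonate the amide at its α-carbon instead of adding to it. That leads to β-elimination of silanolate or to stalled conversion.
- Fallback (sets out from 3 and 6, comes back at 7): the oxidation level of the electrophile is changed. Amide 3 is reduced with i-Bu2AlH (THF, −78 °C) to (R)-3-(tert-butyldimethylsilyloxy)tetradecanal F1. The dianion of 6 adds to this far more electrophilic carbonyl group at −78 °C in an aldol addition. This gives 6-[(6R)-6-(tert-butyldimethylsilyloxy)-4-hydroxy-2-oxoheptadecyl]-2,2-dimethyl-4H-1,3-dioxin-4-one F2 as a mixture of carbinol epimers, which is of no consequence. Dess–Martin periodinane (CH2Cl2, rt) then oxidises the β-hydroxy ketone to 7.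

Step 6.
- What may go wrong: closure may occur through the wrong pair of atoms (attack of C6 or of the C5 enol oxygen on the ester carbonyl). Base-induced β-elimination of the silyloxy group may also occur before the ring has formed.
- Fallback (sets out from 7, comes back at 14): the C2–C7 bond formation is kept, but C1 and the C3 oxygen stay tied up in the dioxinone ring, where the carboxyl carbon cannot act as the electrophile. Treatment of 7 with Et3N in CH2Cl2 at rt generates the dioxinone dienolate, whose α-carbon (C2) attacks the C7 ketone. Loss of water gives (R)-7-hydroxy-2,2-dimethyl-5-[2-(tert-butyldimethylsilyloxy)tridecyl]-4H-benzo[d][1,3]dioxin-4-one F3. The conditions of step 7 then open its acetonide to the salt of 12 and carry on through 13 to 14.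

Step 7.
- What may go wrong: saponification of the di-ortho-substituted, hydrogen-bonded ester may be slow. Decarboxylation may be incomplete before the acid stage, followed by lactonisation of the freed alcohol onto the remaining carboxyl group. The hot resorcinolate may also be oxidised by air.
- Fallback (sets out from 7, comes back at 14): the ester is exchanged for one that falls off under neutral conditions, and the three events are separated. Acylketene 8 released from 7 (toluene, 110 °C) is trapped with benzyl alcohol to give benzyl (R)-9-(tert-butyldimethylsilyloxy)-3,5,7-trioxoicosanoate F4. This is aromatised as in step 6 (Cs2CO3, i-PrOH/CH2Cl2, then AcOH) to benzyl (R)-2,4-dihydroxy-6-[2-(tert-butyldimethylsilyloxy)tridecyl]benzoate F5. Hydrogenolysis (H2, Pd/C, EtOAc) frees acid 12, now isolated. Heating 12 in DMF at about 120 °C expels CO2 to give 13, and aqueous HCl in MeOH/THF converts 13 into 14.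

**Further compounds**
F1 | step 4 | (R)-3-(tert-butyldimethylsilyloxy)tetradecanal | CCCCCCCCCCC[C@H](CC=O)O[Si](C)(C)C(C)(C)C
F2 | step 4 | 6-[(6R)-6-(tert-butyldimethylsilyloxy)-4-hydroxy-2-oxoheptadecyl]-2,2-dimethyl-4H-1,3-dioxin-4-one (both epimers at the new carbinol) | CCCCCCCCCCC[C@H](CC(O)CC(=O)CC1=CC(=O)OC(C)(C)O1)O[Si](C)(C)C(C)(C)C
F3 | step 6 | (R)-7-hydroxy-2,2-dimethyl-5-[2-(tert-butyldimethylsilyloxy)tridecyl]-4H-benzo[d][1,3]dioxin-4-one | CCCCCCCCCCC[C@H](Cc1cc(O)cc2OC(C)(C)OC(=O)c12)O[Si](C)(C)C(C)(C)C
F4 | step 7 | benzyl (R)-9-(tert-butyldimethylsilyloxy)-3,5,7-trioxoicosanoate | CCCCCCCCCCC[C@H](CC(=O)CC(=O)CC(=O)CC(=O)OCc1ccccc1)O[Si](C)(C)C(C)(C)C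
F5 | step 7 | benzyl (R)-2,4-dihydroxy-6-[2-(tert-butyldimethylsilyloxy)tridecyl]benzoate | CCCCCCCCCCC[C@H](Cc1cc(O)cc(O)c1C(=O)OCc1ccccc1)O[Si](C)(C)C(C)(C)C
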